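At 1.0 h you want to read target and substrate in the flask, and what you hold is the alder run, followed to 12.0 min at a higher loading of spent carrier.

all flasks: substrate 0.35 M
- alder: salt in the second phase 1.3 equiv; spent carrier 7.5 mol%; run made earlier
- flask: salt in the second phase 1.30 equiv; spent carrier 5 mol%; time 1.0 h; volume of the second phase over the first 1.0

alder run (percent of the substrate charged)

| time / min | target / % | substrate / % |
|---|---|---|
| 1.00 | 0.5 | 99.4 |
| 1.50 | 1.9 | 98.0 |
| 2.50 | 3.0 | 96.7 |
| 4.00 | 5.1 | 94.9 |
| 8.00 | 10.4 | 90.2 |
| 12.0 | 14.4 | 84.9 |

(each reading ± 0.3 percentage points)

- concentration of target at 1.0 h, in M
- concentration of substrate at 1.0 h, in M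

- in the second phase: salt in the second phase, spent salt in the second phase; everything else is in the first
- charges count per volume of the first phase; a concentration in a rate is the amount of a species over the volume of its own phase; every rate counts per litre of the first phase
- steps that have been proposed: spent carrier + salt in the second phase <-> fresh carrier + spent salt in the second phase; substrate + fresh carrier -> target + spent carrier; fresh carrier <-> dormant form
- the earlier runs hold the two phases in the same ratio of volumes as the flask asked about

In the alder run, target and substrate add up close to the charge, so I take substrate in this flask as the charge minus target. Between 4.00 min and 12.0 min, the alder target rises by 0.0116 /min of the charge, a reading that carries the scatter. Each proposed step takes carrier once, so I scale that rate by 5 mol% over 7.5 mol% and multiply by the time. The result is the frozen conversion Φ, the share of the substrate charge that the early rate, held unchanged, turns over in the whole time: 0.465.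

Held frozen, this gives 0.163 M of target in the flask. A rate in step with substrate (pseudo-first-order) gives a tighter upper end of my estimate, 1 − exp(−Φ) of the charge, 0.130 M. For the lower end of my estimate, I let fresh carrier fall in step with substrate too, so that the rate follows substrate squared. That gives 1 − 1/(1 + Φ) of the charge, 0.111 M. I commit to target between these two.

The forecast gives 0.15 M of target and 0.2 M of substrate. It also scales by loading, since “All proposed steps are linear in total carrier”, but it uses its own first-order fit. Its target stands below the frozen value and above my tighter upper end.

The flask gives 0.124 M of target and 0.226 M of substrate, which puts its target inside my bracket.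

    spent carrier + salt in the second phase ⇌ fresh carrier + spent salt in the second phase (K = 0.370, k = 2.60 /M/min)
    substrate + fresh carrier → target + spent carrier (k = 0.900 /M/min)
    fresh carrier ⇌ dormant form (K = 0.380, k = 0.0280 /min)

Take the neighbouring flask with 12 mol% of spent carrier, its other charges and time as in the flask. Its Φ is 1.12, and the same two expressions put its target between 0.185 M and 0.235 M. That neighbouring flask gives 0.195 M of target at 1.0 h.

The data were computed for an exercise, noise included.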